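## The problem

CNP0312791.1 is a cis-fused eremophilane. Ring A (C1–C2–C3–C4–C5–C10) carries the C2 ketone and the C4 methyl; ring B (C5–C6–C7–C8–C9–C10) carries the C7 isopropenyl group and the two acyloxy groups at C8 and C9. The rings share the bond between quaternary C5 (angular methyl) and C10, whose hydrogen lies on the same face as that methyl.

Six ring stereocentres must be set (4S,5R,7R,8R,9S,10S in eremophilane numbering), plus the (R) centre of the 2-methylbutanoate. With β defined as the face of the C5 methyl, the C4 methyl, the isopropenyl group and H-10 are β and both ester oxygens are α.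

C7 can be taken from the chiral pool and can hand its configuration to C5 through a suprafacial rearrangement. C5, being quaternary, can then fix C10. Because the 5-methyl and 7-isopropenyl groups lock ring B in one chair, C5 and C7 together also decide the faces at C8 and C9.

The C4/C5 pair needs the two methyl groups cis next to a quaternary carbon. The C8/C9 diol is cis but carries two different esters, so the two oxygens must be introduced or acylated one after the other.

Several groups are fragile. The isopropenyl alkene does not survive strong protic acid or electrophilic oxidants. The tiglate is a Michael acceptor. A cis-diol monoester can pass its acyl group to the neighbouring oxygen. The α-centre of the 2-methylbutanoyl group can epimerise when the acid is activated.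

The feature that opens the route is the position of C1: it lies between the C2 carbonyl and the ring-fusion carbon C10, and C10 is flanked on its other side by the oxygenated carbon C9. A carbene centred on C1 that adds across a C9=C10 double bond of a preformed ring B therefore makes C1–C10, closes ring A, and leaves C9 inside a ketone-activated cyclopropane that can be opened again to functionalise C9.

## Retrosynthesis

**Esters and ketone.** The C2 ketone of target 32 is masked as the dioxolane 31, and the C9–O acyl bond is cut first, giving alcohol 28 and tiglic acid 29. The tiglate goes on last because it is the more reactive ester and because the C9 hydroxyl is the hindered one; forming it while C8 is already esterified removes any need to tell two hydroxyls apart. The forward step must acylate an axial alcohol without moving the neighbouring ester.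

**C9–H and C8–O.** Alcohol 28 is traced to ketone 27 (cut of C9–H), and the C8–O ester bond of 27 is cut with inversion to the 8β-hydroxy ketone 25 and (R)-2-methylbutanoic acid 26. A C9 ketone is preferred over any alkene-based entry to the diol because enolate chemistry at C8 is blind to the isopropenyl group, whereas dihydroxylation or epoxidation of a ring alkene is not. The forward reactions must deliver hydride to the β face of C9 and the carboxylate to the α face of C8.

**C8–O and the C9 carbonyl.** Removing the C8 oxygen gives keto ketal 23. Its C9 carbonyl comes from alcohol 22, this from iodide 20 and iodo ketone 19, and reconnecting C9 to C1 gives the cyclopropyl ketone 17. Iodide is chosen over an oxygen nucleophile for opening 17 because it opens cyclopropyl ketones under aprotic, cold conditions; an acid-mediated acetolysis would also attack the isopropenyl group. The price is two extra operations (ketalization before any base, then C–I to C–O by a radical).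

**Key cut.** Cutting C1–C10 and C1–C9 of 17 leads to the diazoketone 16. This removes ring A, the cyclopropane and three stereocentres in one stroke and leaves a monocyclic ring B with a five-carbon side chain on quaternary C5. Cutting instead at C4–C5 or C5–C10 would leave the quaternary centre to be made in the ring-forming step. The forward step must be selective for the ring alkene over the isopropenyl group and over C–H insertion.

**Side chain.** The diazoketone 16 comes from acid 14 (cut of C1–C2). Acid 14 comes from acid 10 by one-carbon homologation through the diazoketone 12 (cut of C2–C3). The C4 stereocentre lies α to the carboxyl in 10, which is what makes the next cut possible, so the extra carbon is inserted afterwards, with retention at the migrating carbon.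

**C4–C5.** Acid 10 is cut between C4 and C5 by an Ireland–Claisen transform to the trans allylic propanoate 7, made from alcohol 5 and propanoic acid 6. The rearrangement forms the quaternary centre intramolecularly, transfers the C–O configuration to C5, and sets C4 from the ketene acetal geometry. A conjugate addition to the enone would form the same bond but offers no control at C4.

**Ring B.** Alcohol 5 goes back through the chloro alcohol 4 and the chloro enone 3 to car-3-en-5-one 2 and (+)-3-carene 1. Ring B has methyl and isopropenyl in a 1,3 relationship, which the carvone and limonene series (1,4) cannot supply. 3-Carene can: its cyclopropane, once conjugated to a ketone, opens to exactly this pattern with the correct absolute configuration at C7.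

## Roads not taken

**Alternative 1:** The cut removes ring B across C5–C6 and C7–C8. A ring A dienyl ether A1 (C5(Me)=C10–C9H=C8H–OPMB) would combine with methyl acrylate A2 in a Diels–Alder reaction to give the endo adduct A3, with the C7 ester cis to the C8 ether and a C9=C10 alkene.
- Merits: it is convergent, uses no diazo compounds, and brings the C8 oxygen and the C7 carbon in the ring-forming step with the regiochemistry set by the alkoxy group.
- Weak points: the diene terminus C5 is fully substituted and ring A holds its methyl cis to the rest of the diene, so the s-cis conformer is strained and a quaternary centre would have to form in an intermolecular cycloaddition. Endo addition gives C7/C8 cis where the target is trans. The ester must still become isopropenyl. C10 is left sp2, and any syn addition across C9=C10 puts H-10 and O-9 on the same face, whereas the target has them on opposite faces.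
- Comparison: for placing the C8 oxygen this road is better than the chosen one, which needs a late enolate oxidation and an inversion. The chosen plan sets against it a quaternary centre made by an intramolecular rearrangement and a C10 fixed in the ring closure itself.

**Alternative 2:** The cut is at C5–C10 and C6–C7. Heating the acyclic triene A4 ((E,Z)-diene, (E)-vinyl sulfone) would give the cis-fused octalin sulfone A5 with a C8=C9 alkene.
- Merits: both rings and four stereocentres form in one thermal step. The alkene sits exactly where the diol is needed while the isopropenyl group is still masked as a silyl ether of the tertiary alcohol, so a cis-dihydroxylation would meet no competing alkene. In this respect it is better than the chosen plan, which spends steps 11–15 to bring C8 and C9 to the same point.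
- Weak points: (Z)-dienes reach the reactive conformation with difficulty and tend to isomerise by 1,5-hydrogen shift at the temperatures needed. The dienophile carbon C5 is fully substituted. The only stereocentre present (C4) sits on a flexible tether and would have to control both face and endo/exo mode. A4 needs a long linear preparation with three defined alkenes. Afterwards the sulfone must be removed reductively, the two hydroxyls of the diol told apart, and the tertiary alcohol dehydrated toward the methyl groups only.
- Comparison: the chosen plan offers a chiral-pool ring B, a tether that permits only one face, and oxygens introduced one at a time.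

**Alternative 3:** The cut is at C5–C6 and C9–C10. Dichloroketene A7 would add across the C5(Me)=C10H alkene of the ring A alkene A6 to give the cis-fused dichlorocyclobutanone A8, with C9 as the carbonyl carbon and C6 as the CCl2 carbon.
- Merits: the [2+2] addition is suprafacial on the alkene, so the cis relationship of the C5 methyl and H-10 is certain. The quaternary centre forms under mild conditions. C9 arrives as a carbonyl, which is better than the chosen plan, where four steps (11–14) are needed to reach that state.
- Weak points: the four-membered ring holds only C6 and C9 of ring B. C7 and C8, with the isopropenyl group and an oxygen, would have to be inserted between them, a two-carbon ring expansion with two new stereocentres for which no single reliable operation exists. The chlorines must be removed, and facial selectivity rests on the C4 methyl alone.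
- Comparison: the chosen plan closes ring A onto a complete ring B whose C7 centre is bought, at the cost of a longer path to the C9 ketone.

Key step: step 10

Assumption: ester 7, enolised without polar cosolvent, rearranges through the chair-like transition state usual for this ketene acetal geometry in cyclohexenyl esters; numbering and α/β descriptors are those of eremophilane (β = face of the C5 methyl).

## Route

Step 1
Reactants: 1 (+)-3-carene
Product: 2 (1R,6S)-4,7,7-trimethylbicyclo[4.1.0]hept-3-en-2-one (car-3-en-5-one)
Conditions: t-BuOOH, CrO3 (cat.), CH2Cl2, rt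
Reagents that add atoms: tert-butyl hydroperoxide (CC(C)(C)OO)
Why: Chromium-catalysed allylic oxidation; the methylene next to the unsubstituted alkene carbon, which is also cyclopropylcarbinyl, is the preferred site in 3-carene, and the two cyclopropane stereocentres are untouched.

Step 2
Reactants: 2
Product: 3 (5S)-5-(2-chloropropan-2-yl)-3-methylcyclohex-2-en-1-one
Conditions: HCl (g), Et2O, 0 °C
Reagents that add atoms: hydrogen chloride (Cl)
Why: Homoconjugate hydrochlorination of a cyclopropyl ketone: the protonated enone opens the cyclopropane bond that overlaps with the carbonyl π system at its tertiary carbon, chloride is trapped there and the dienol tautomerises to the enone. The remaining ring stereocentre is not involved and becomes C7.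

Step 3
Reactants: 3
Product: 4 (1S,5S)-5-(2-chloropropan-2-yl)-3-methylcyclohex-2-en-1-ol (cis)
Conditions: NaBH4, CeCl3·7H2O, MeOH, −78 → 0 °C
Reagents that add atoms: none
Why: Luche 1,2-reduction; axial hydride delivery to the half-chair with the bulky 5-substituent equatorial gives the pseudo-equatorial cis alcohol, as with other 5-substituted cyclohexenones. The tertiary chloride does not solvolyse under these cold, brief conditions.

Step 4
Reactants: 4
Product: 5 (1S,5S)-3-methyl-5-(prop-1-en-2-yl)cyclohex-2-en-1-ol (cis)
Conditions: KOtBu (2.5 equiv), THF, 0 °C → rt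
Reagents that add atoms: none
Why: E2 dehydrochlorination of a tertiary chloride with a bulky base removes one of six methyl hydrogens and not the single ring methine hydrogen (Hofmann orientation), giving the isopropenyl group. It is run on the alkoxide and not on enone 3, where an α'-enolate would displace chloride and close the cyclopropane again.

Step 5
Reactants: 5; 6 propanoic acid
Product: 7 (1R,5S)-3-methyl-5-(prop-1-en-2-yl)cyclohex-2-en-1-yl propanoate (trans)
Conditions: PPh3, DIAD, THF, 0 °C → rt
Reagents that add atoms: none
Why: Mitsunobu esterification with inversion at the carbinol carbon turns the cis alcohol into the trans ester, whose C–O bond lies on the face opposite to the isopropenyl group. Attack at the methyl-bearing alkene terminus is disfavoured.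

Step 6
Reactants: 7
Product: 10 (2R)-2-[(1S,5R)-1-methyl-5-(prop-1-en-2-yl)cyclohex-2-en-1-yl]propanoic acid, via silyl ketene acetal 8 (not isolated), via trimethylsilyl ester 9 (not isolated)
Conditions: LiN(iPr)2 (LDA), THF, −78 °C; Me3SiCl, −78 → 65 °C; aq. citric acid
Reagents that add atoms: none
Why: Ireland–Claisen rearrangement; the [3,3] shift is suprafacial, so C4–C5 forms on the face that carried the ester oxygen (trans to isopropenyl) and C5 is set by chirality transfer. Enolisation without polar cosolvent gives the ketene acetal with its methyl cis to the ring oxygen, and the chair-like transition state then places the C4 methyl so that it will be cis to the C5 methyl once ring A is closed.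

Step 7
Reactants: 10
Product: 12 (3R)-1-diazo-3-[(1S,5R)-1-methyl-5-(prop-1-en-2-yl)cyclohex-2-en-1-yl]butan-2-one, via acid chloride 11 (not isolated)
Conditions: 1-chloro-N,N,2-trimethylprop-1-en-1-amine, CH2Cl2, 0 °C → rt; then CH2N2 (3 equiv), Et2O, 0 °C
Reagents that add atoms: diazomethane (C=[N+]=[N-])
Why: Acylation of diazomethane, the first stage of an Arndt–Eistert homologation. The chloroenamine forms the acid chloride without releasing HCl (which would add to the isopropenyl group), and no amine base is present that could epimerise C4 through a ketene.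

Step 8
Reactants: 12
Product: 14 (3S)-3-[(1R,5R)-1-methyl-5-(prop-1-en-2-yl)cyclohex-2-en-1-yl]butanoic acid, via ketene 13 (not isolated)
Conditions: PhCO2Ag (cat.), Et3N, THF/H2O, rt, dark
Reagents that add atoms: water (O)
Why: Silver-promoted Wolff rearrangement; the secondary alkyl group migrates with retention, so C4 keeps its configuration, and water adds to the ketene. C3 is now a methylene and the carboxyl carbon is C2.

Step 9
Reactants: 14
Product: 16 (4S)-1-diazo-4-[(1R,5R)-1-methyl-5-(prop-1-en-2-yl)cyclohex-2-en-1-yl]pentan-2-one, via acid chloride 15 (not isolated)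
Conditions: 1-chloro-N,N,2-trimethylprop-1-en-1-amine, CH2Cl2, 0 °C → rt; then CH2N2 (3 equiv), Et2O, 0 °C
Reagents that add atoms: diazomethane (C=[N+]=[N-])
Why: Acylation of diazomethane under the same HCl-free conditions adds C1 as the diazo carbon. No stereocentre is adjacent to the acyl carbon any more.

Step 10
Reactants: 16
Product: 17 1α,9α-cyclo-10βH-eremophil-11-en-2-one (tricyclic cyclopropyl ketone; C1 bridges C9 and C10 on the α face; H-9 and H-10 β)
Conditions: Rh2(OAc)4 (1 mol %), CH2Cl2, 40 °C, slow addition of 16
Reagents that add atoms: none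
Why: Rh2(OAc)4 takes up the diazo carbon, N2 leaves, and the electrophilic rhodium carbenoid at C1 adds to the cis-disubstituted C9=C10 alkene in a concerted, asynchronous [2+1] step; this is the long-established intramolecular cyclopropanation of 1-diazoalk-6-en-2-ones to bicyclo[4.1.0]heptan-2-ones. Ring A closes as a six-membered ring through C1–C10 (exo attack on the nearer alkene carbon), and the three-membered ring closes in the same step through C1–C9. C9 and C10 are set by the tether: it is anchored at quaternary C5 and only four atoms long, so C1 can reach only the alkene face that carries C4, which puts C1 on the α face and leaves H-9 and H-10 β, cis to the C5 methyl; the cis geometry of the alkene is carried over stereospecifically. C1 has no freedom, its hydrogen being forced to the outside of the two rings it joins. The step needs chemoselectivity for the ring alkene: the isopropenyl group sits on the opposite face of ring B and could be reached only through an eight-membered ring, the only C–H bonds in a 1,5 relationship to the carbene are the primary ones of the C4 methyl because C5 is quaternary, and slow addition suppresses carbene dimerisation. C4, C5 and C7 are spectators.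

Step 11
Reactants: 17
Product: 19 9β-iodo-10βH-eremophil-11-en-2-one, via silyl enol ether 18 (not isolated)
Conditions: Me3SiI, 2,6-di-tert-butylpyridine (cat.), CH2Cl2, −40 → 0 °C; then 0.5 M HCl, THF, 0 °C
Reagents that add atoms: iodotrimethylsilane (C[Si](C)(C)I)
Why: Homoconjugate opening of a cyclopropyl ketone by a silyl iodide: O-silylation activates the ketone and iodide attacks C9 with inversion, cleaving C1–C9, the cyclopropane bond that overlaps with the carbonyl π system (C1–C10 lies near its nodal plane and C10 is fully substituted). The aprotic, cold conditions spare the isopropenyl group; C10 keeps its β hydrogen, so the decalin is cis-fused.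

Step 12
Reactants: 19
Product: 20 2,2-ethylenedioxy-9β-iodo-10βH-eremophil-11-ene
Conditions: Me3SiOCH2CH2OSiMe3, Me3SiOTf (cat.), CH2Cl2, −78 → −20 °C
Reagents that add atoms: 1,2-bis(trimethylsilyloxy)ethane (C[Si](C)(C)OCCO[Si](C)(C)C)
Why: Silyl-triflate-catalysed ketalization under aprotic conditions. C2 is masked before any base is used, because the C1 enolate of 19 would displace iodide and re-form the cyclopropane, and so that C2 cannot compete in the later enolate chemistry at C9.

Step 13
Reactants: 20
Product: 22 2,2-ethylenedioxy-10βH-eremophil-11-en-9-ol (both C9 epimers), via hydroperoxide 21 (not isolated)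
Conditions: Bu3SnH (slow addition), Et3B (cat.), dry air, toluene, 0 °C → rt
Reagents that add atoms: dioxygen (O=O)
Why: Radical hydroxylation of a secondary iodide: the C9 radical is trapped by O2 faster than by the tin hydride kept at low concentration, and the hydroperoxide is reduced in the flask. The radical path is insensitive to the axial C4 that would hinder an SN2 displacement at C9, and both epimers are usable because C9 becomes a ketone next.

Step 14
Reactants: 22
Product: 23 2,2-ethylenedioxy-10βH-eremophil-11-en-9-one
Conditions: DMP, NaHCO3, CH2Cl2, rt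
Reagents that add atoms: none
Why: Periodinane oxidation of a secondary alcohol under buffered, non-enolising conditions; both epimers converge. H-10, now α to the ketone, is not at risk, since the cis fusion is the more stable one here (it keeps the 5-methyl and 7-isopropenyl groups equatorial on ring B).

Step 15
Reactants: 23
Product: 25 2,2-ethylenedioxy-8β-hydroxy-10βH-eremophil-11-en-9-one, via potassium enolate 24 (not isolated)
Conditions: KN(SiMe3)2, THF, −78 °C; 2-(benzenesulfonyl)-3-phenyloxaziridine, −78 °C; aq. NH4Cl
Reagents that add atoms: 2-(benzenesulfonyl)-3-phenyloxaziridine (O=S(=O)(c1ccccc1)N1OC1c1ccccc1)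
Why: Enolate hydroxylation with an N-sulfonyloxaziridine; kinetic deprotonation takes the C8 methylene and not the hindered ring-fusion hydrogen, and the reagent leaves the isopropenyl alkene alone, as a peracid would not. With ring B locked, oxygen is expected to enter axially on the β face, anti to the pseudo-axial H-7 (an equatorial approach would eclipse the C7–C11 bond), giving the 8β alcohol.

Step 16
Reactants: 25; 26 (R)-2-methylbutanoic acid
Product: 27 2,2-ethylenedioxy-9-oxo-10βH-eremophil-11-en-8α-yl (2R)-2-methylbutanoate
Conditions: PPh3, DIAD, toluene, 0 °C → rt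
Reagents that add atoms: none
Why: Mitsunobu esterification; SN2 displacement by the carboxylate at the carbon next to the ketone inverts C8, turning the axial 8β alcohol into the equatorial 8α ester, trans to the isopropenyl group. The acid reacts as a carboxylate, so its α-centre is never activated toward enolisation.

Step 17
Reactants: 27
Product: 28 2,2-ethylenedioxy-9α-hydroxy-10βH-eremophil-11-en-8α-yl (2R)-2-methylbutanoate
Conditions: NaBH4, CeCl3·7H2O, MeOH/THF, −78 °C; AcOH quench
Reagents that add atoms: none
Why: Ketone reduction under Luche conditions; the α face of C9 is screened by the axial C4 of ring A (1,3-diaxial), so hydride adds from the β face and gives the axial 9α alcohol, cis to the C8 ester. The cold, weakly basic medium and the acidic quench keep the acyl group on the equatorial C8 oxygen.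

Step 18
Reactants: 28; 29 tiglic acid [(E)-2-methylbut-2-enoic acid]
Product: 31 2,2-ethylenedioxy-8α-[(2R)-2-methylbutanoyloxy]-10βH-eremophil-11-en-9α-yl (E)-2-methylbut-2-enoate, via mixed anhydride 30 (not isolated)
Conditions: 2,4,6-Cl3C6H2COCl, Et3N, toluene, rt; then 28, DMAP, toluene, 80 °C
Reagents that add atoms: none
Why: Yamaguchi esterification; the mixed anhydride with DMAP is an established way to put a tiglate on a hindered secondary alcohol without isomerising the (E) double bond. No stereocentre is formed or broken.

Step 19
Reactants: 31
Product: 32 (4S,5R,7R,8R,9S,10S)-8-[(2R)-2-methylbutanoyloxy]-9-[(E)-2-methylbut-2-enoyloxy]eremophil-11-en-2-one (CNP0312791.1; 8α,9α-diester, 10βH)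
Conditions: PPTS, acetone/H2O, 50 °C
Reagents that add atoms: water (O)
Why: Mild acid-catalysed hydrolysis of the dioxolane; the conditions are weak enough to leave both esters, the tiglate geometry and the isopropenyl group untouched.

## Compound list

1 | (+)-3-carene, (1S,6R)-3,7,7-trimethylbicyclo[4.1.0]hept-3-ene | CC1=CC[C@@H]2[C@H](C1)C2(C)C | starting material
2 | (1R,6S)-4,7,7-trimethylbicyclo[4.1.0]hept-3-en-2-one (car-3-en-5-one) | CC1=CC(=O)[C@@H]2[C@H](C1)C2(C)C | intermediate
3 | (5S)-5-(2-chloropropan-2-yl)-3-methylcyclohex-2-en-1-one | CC(C)(Cl)[C@H]1CC(C)=CC(=O)C1 | intermediate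
4 | (1S,5S)-5-(2-chloropropan-2-yl)-3-methylcyclohex-2-en-1-ol (cis) | CC(C)(Cl)[C@H]1CC(C)=C[C@@H](O)C1 | intermediate
5 | (1S,5S)-3-methyl-5-(prop-1-en-2-yl)cyclohex-2-en-1-ol (cis) | C=C(C)[C@H]1CC(C)=C[C@@H](O)C1 | intermediate
6 | propanoic acid | CCC(=O)O | starting material
7 | (1R,5S)-3-methyl-5-(prop-1-en-2-yl)cyclohex-2-en-1-yl propanoate (trans) | C=C(C)[C@H]1CC(C)=C[C@H](OC(=O)CC)C1 | intermediate
8 | (E)-trimethylsilyl ketene acetal of 7 (C-methyl cis to the ring oxygen) | C=C(C)[C@H]1CC(C)=C[C@H](O/C(O[Si](C)(C)C)=C\C)C1 | intermediate (not isolated)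
9 | trimethylsilyl (2R)-2-[(1S,5R)-1-methyl-5-(prop-1-en-2-yl)cyclohex-2-en-1-yl]propanoate | C=C(C)[C@H]1C[C@@]([C@@H](C)C(=O)O[Si](C)(C)C)(C)C=CC1 | intermediate (not isolated)
10 | (2R)-2-[(1S,5R)-1-methyl-5-(prop-1-en-2-yl)cyclohex-2-en-1-yl]propanoic acid | C=C(C)[C@H]1C[C@@]([C@@H](C)C(=O)O)(C)C=CC1 | intermediate
11 | (2R)-2-[(1S,5R)-1-methyl-5-(prop-1-en-2-yl)cyclohex-2-en-1-yl]propanoyl chloride | C=C(C)[C@H]1C[C@@]([C@@H](C)C(=O)Cl)(C)C=CC1 | intermediate (not isolated)
12 | (3R)-1-diazo-3-[(1S,5R)-1-methyl-5-(prop-1-en-2-yl)cyclohex-2-en-1-yl]butan-2-one | C=C(C)[C@H]1C[C@@]([C@@H](C)C(=O)C=[N+]=[N-])(C)C=CC1 | intermediate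
13 | (3S)-3-[(1S,5R)-1-methyl-5-(prop-1-en-2-yl)cyclohex-2-en-1-yl]but-1-en-1-one (ketene) | C=C(C)[C@H]1C[C@@]([C@@H](C)C=C=O)(C)C=CC1 | intermediate (not isolated)
14 | (3S)-3-[(1R,5R)-1-methyl-5-(prop-1-en-2-yl)cyclohex-2-en-1-yl]butanoic acid | C=C(C)[C@H]1C[C@@]([C@@H](C)CC(=O)O)(C)C=CC1 | intermediate
15 | (3S)-3-[(1R,5R)-1-methyl-5-(prop-1-en-2-yl)cyclohex-2-en-1-yl]butanoyl chloride | C=C(C)[C@H]1C[C@@]([C@@H](C)CC(=O)Cl)(C)C=CC1 | intermediate (not isolated)
16 | (4S)-1-diazo-4-[(1R,5R)-1-methyl-5-(prop-1-en-2-yl)cyclohex-2-en-1-yl]pentan-2-one | C=C(C)[C@H]1C[C@@]([C@@H](C)CC(=O)C=[N+]=[N-])(C)C=CC1 | intermediate (precursor of the key step)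
17 | 1α,9α-cyclo-10βH-eremophil-11-en-2-one (4β,5β-dimethyl, 7β-isopropenyl; cyclopropane C1–C9–C10 on the α face) | C=C(C)[C@H]1C[C@@]2(C)[C@@H]3[C@H](C(=O)C[C@@H]2C)[C@@H]3C1 | intermediate (product of the key step)
18 | 9β-iodo-2-(trimethylsilyloxy)-10βH-eremophila-1,11-diene | C=C(C)[C@H]1C[C@@]2(C)[C@H](C=C(O[Si](C)(C)C)C[C@@H]2C)[C@@H](I)C1 | intermediate (not isolated)
19 | 9β-iodo-10βH-eremophil-11-en-2-one | C=C(C)[C@H]1C[C@@]2(C)[C@H](CC(=O)C[C@@H]2C)[C@@H](I)C1 | intermediate
20 | 2,2-ethylenedioxy-9β-iodo-10βH-eremophil-11-ene | C=C(C)[C@H]1C[C@@]2(C)[C@H](CC3(OCCO3)C[C@@H]2C)[C@@H](I)C1 | intermediate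
21 | 2,2-ethylenedioxy-9-hydroperoxy-10βH-eremophil-11-ene (both C9 epimers) | C=C(C)[C@H]1C[C@@]2(C)[C@H](CC3(OCCO3)C[C@@H]2C)C(OO)C1 | intermediate (not isolated)
22 | 2,2-ethylenedioxy-10βH-eremophil-11-en-9-ol (both C9 epimers) | C=C(C)[C@H]1C[C@@]2(C)[C@H](CC3(OCCO3)C[C@@H]2C)C(O)C1 | intermediate
23 | 2,2-ethylenedioxy-10βH-eremophil-11-en-9-one | C=C(C)[C@H]1C[C@@]2(C)[C@H](CC3(OCCO3)C[C@@H]2C)C(=O)C1 | intermediate
24 | potassium 8(9)-enolate of 23 | C=C(C)[C@H]1C[C@@]2(C)[C@H](CC3(OCCO3)C[C@@H]2C)C([O-])=C1.[K+] | intermediate (not isolated)
25 | 2,2-ethylenedioxy-8β-hydroxy-10βH-eremophil-11-en-9-one | C=C(C)[C@H]1C[C@@]2(C)[C@H](CC3(OCCO3)C[C@@H]2C)C(=O)[C@H]1O | intermediate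
26 | (R)-2-methylbutanoic acid | CC[C@@H](C)C(=O)O | starting material
27 | 2,2-ethylenedioxy-9-oxo-10βH-eremophil-11-en-8α-yl (2R)-2-methylbutanoate | C=C(C)[C@H]1C[C@@]2(C)[C@H](CC3(OCCO3)C[C@@H]2C)C(=O)[C@@H]1OC(=O)[C@H](C)CC | intermediate
28 | 2,2-ethylenedioxy-9α-hydroxy-10βH-eremophil-11-en-8α-yl (2R)-2-methylbutanoate | C=C(C)[C@H]1C[C@@]2(C)[C@H](CC3(OCCO3)C[C@@H]2C)[C@H](O)[C@@H]1OC(=O)[C@H](C)CC | intermediate
29 | tiglic acid, (E)-2-methylbut-2-enoic acid | C/C=C(\C)C(=O)O | starting material
30 | (E)-2-methylbut-2-enoic 2,4,6-trichlorobenzoic anhydride | C/C=C(\C)C(=O)OC(=O)c1c(Cl)cc(Cl)cc1Cl | intermediate (not isolated)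
31 | 2,2-ethylenedioxy-8α-[(2R)-2-methylbutanoyloxy]-10βH-eremophil-11-en-9α-yl (E)-2-methylbut-2-enoate | C=C(C)[C@H]1C[C@@]2(C)[C@H](CC3(OCCO3)C[C@@H]2C)[C@H](OC(=O)/C(C)=C/C)[C@@H]1OC(=O)[C@H](C)CC | intermediate
32 | (4S,5R,7R,8R,9S,10S)-8-[(2R)-2-methylbutanoyloxy]-9-[(E)-2-methylbut-2-enoyloxy]eremophil-11-en-2-one (CNP0312791.1) | C=C(C)[C@H]1C[C@@]2(C)[C@H](CC(=O)C[C@@H]2C)[C@H](OC(=O)/C(C)=C/C)[C@@H]1OC(=O)[C@H](C)CC | target

## Step count and least certain steps

Total: 19 steps. Longest linear sequence: 19 steps, from (+)-3-carene 1 to 32; acids 6, 26 and 29 enter as bought components.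

**Step 10 (key step).** The carbenoid may be diverted before it reaches the alkene (dimerisation, insertion into the C–H bonds of the C4 methyl), or the addition may be slow because the tether must fold over a quaternary centre. The fallback makes the same two bonds from a platinum vinyl carbenoid instead of a diazoketone. It sets out from acid 10 and returns at 17.
- Acid 10 is reduced with LiAlH4 to (2R)-2-[(1S,5R)-1-methyl-5-(prop-1-en-2-yl)cyclohex-2-en-1-yl]propan-1-ol F1 and oxidised with DMP to the aldehyde F2.
- Addition of HC≡CMgBr gives the propargylic alcohol F3 (both C3 epimers serve), which is acetylated (Ac2O, DMAP) to the propargylic acetate F4.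
- PtCl2 in toluene at 80 °C brings about the 1,2-acyloxy shift and cyclopropanation of C9=C10 (a Rautenstrauch-type enyne cycloisomerisation), giving the tricyclic enol acetate F5.
- K2CO3 in MeOH cleaves the enol acetate to the cyclopropyl ketone 17.

**Step 6.** Part of the rearrangement may pass through a boat-like transition state, or the enolate geometry may erode, lowering the diastereoselectivity at C4. The fallback separates the two tasks. It sets out from alcohol 5 and returns at 10.
- Alcohol 5 is esterified with acetic acid under Mitsunobu conditions to the trans acetate F6.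
- Ireland–Claisen rearrangement of F6 (no C4 centre at stake) gives the cyclohexenylacetic acid F7.
- F7 is coupled through its pivaloyl mixed anhydride with lithiated (R)-4-benzyl-2-oxazolidinone to the imide F8.
- Methylation (NaN(SiMe3)2, MeI, −78 °C) under auxiliary control gives the methylated imide F9.
- LiOH/H2O2 releases acid 10.

**Step 11.** Adventitious HI may add to the isopropenyl group, or the iodo ketone may close back to 17 during work-up. The fallback masks the alkene and uses protic acetolysis. It sets out from 17 and returns at 22.
- Pyridinium tribromide in CH2Cl2 at −20 °C converts 17 into the 11,12-dibromide F10.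
- AcOH with catalytic H2SO4 opens the cyclopropane at C9 with inversion to the 9β-acetoxy dibromide F11.
- Zinc dust in AcOH regenerates the isopropenyl group, giving the 9β-acetoxy ketone F12.
- Ketalization as in step 12 gives the acetoxy ketal F13.
- K2CO3 in MeOH gives the 9β epimer of alcohol 22.

**Step 15.** Facial selectivity of the oxygen transfer may be poor or reversed (equatorial instead of axial entry). The fallback sets out from 23 and returns at 27: the same hydroxylation of 23 then gives the 8α alcohol F14, which already has the target configuration. It is esterified with retention by a Steglich-type coupling (26, EDC·HCl, cat. DMAP, CH2Cl2, 0 °C) to give 27, so both C8 epimers converge.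

**Step 18.** Acylation of the hindered axial C9 hydroxyl may be slow, leaving time for the C8 acyl group to migrate to O9. The fallback builds the tiglate in two stages. It sets out from 28 and returns at 31.
- Alcohol 28 is acylated with 2-(diethoxyphosphoryl)propanoic acid and DCC at room temperature to the phosphonopropanoate F15.
- A Horner–Wadsworth–Emmons reaction with acetaldehyde (LiCl, DBU, MeCN) forms the (E)-2-methylbut-2-enoate 31.

## Further compounds

F1 | step 10 | (2R)-2-[(1S,5R)-1-methyl-5-(prop-1-en-2-yl)cyclohex-2-en-1-yl]propan-1-ol | C=C(C)[C@H]1C[C@@]([C@@H](C)CO)(C)C=CC1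
F2 | step 10 | (2R)-2-[(1S,5R)-1-methyl-5-(prop-1-en-2-yl)cyclohex-2-en-1-yl]propanal | C=C(C)[C@H]1C[C@@]([C@@H](C)C=O)(C)C=CC1
F3 | step 10 | (4R)-4-[(1S,5R)-1-methyl-5-(prop-1-en-2-yl)cyclohex-2-en-1-yl]pent-1-yn-3-ol (both C3 epimers) | C=C(C)[C@H]1C[C@@]([C@@H](C)C(O)C#C)(C)C=CC1
F4 | step 10 | (4R)-4-[(1S,5R)-1-methyl-5-(prop-1-en-2-yl)cyclohex-2-en-1-yl]pent-1-yn-3-yl acetate (both C3 epimers) | C=C(C)[C@H]1C[C@@]([C@@H](C)C(OC(C)=O)C#C)(C)C=CC1
F5 | step 10 | 2-acetoxy-1α,9α-cyclo-10βH-eremophila-2,11-diene | C=C(C)[C@H]1C[C@@]2(C)[C@@H]3[C@H](C(OC(C)=O)=C[C@@H]2C)[C@@H]3C1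
F6 | step 6 | (1R,5S)-3-methyl-5-(prop-1-en-2-yl)cyclohex-2-en-1-yl acetate | C=C(C)[C@H]1CC(C)=C[C@H](OC(C)=O)C1
F7 | step 6 | 2-[(1R,5R)-1-methyl-5-(prop-1-en-2-yl)cyclohex-2-en-1-yl]acetic acid | C=C(C)[C@H]1C[C@@](CC(=O)O)(C)C=CC1
F8 | step 6 | (4R)-4-benzyl-3-{2-[(1R,5R)-1-methyl-5-(prop-1-en-2-yl)cyclohex-2-en-1-yl]acetyl}-1,3-oxazolidin-2-one | C=C(C)[C@H]1C[C@@](CC(=O)N2[C@H](Cc3ccccc3)COC2=O)(C)C=CC1
F9 | step 6 | (4R)-4-benzyl-3-{(2R)-2-[(1S,5R)-1-methyl-5-(prop-1-en-2-yl)cyclohex-2-en-1-yl]propanoyl}-1,3-oxazolidin-2-one | C=C(C)[C@H]1C[C@@]([C@@H](C)C(=O)N2[C@H](Cc3ccccc3)COC2=O)(C)C=CC1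
F10 | step 11 | 11,12-dibromo-1α,9α-cyclo-10βH-eremophilan-2-one (both C11 epimers) | CC(Br)(CBr)[C@H]1C[C@@]2(C)[C@@H]3[C@H](C(=O)C[C@@H]2C)[C@@H]3C1
F11 | step 11 | 9β-acetoxy-11,12-dibromo-10βH-eremophilan-2-one (both C11 epimers) | CC(Br)(CBr)[C@H]1C[C@@]2(C)[C@H](CC(=O)C[C@@H]2C)[C@@H](OC(C)=O)C1
F12 | step 11 | 9β-acetoxy-10βH-eremophil-11-en-2-one | C=C(C)[C@H]1C[C@@]2(C)[C@H](CC(=O)C[C@@H]2C)[C@@H](OC(C)=O)C1
F13 | step 11 | 9β-acetoxy-2,2-ethylenedioxy-10βH-eremophil-11-ene | C=C(C)[C@H]1C[C@@]2(C)[C@H](CC3(OCCO3)C[C@@H]2C)[C@@H](OC(C)=O)C1
F14 | step 15 | 2,2-ethylenedioxy-8α-hydroxy-10βH-eremophil-11-en-9-one | C=C(C)[C@H]1C[C@@]2(C)[C@H](CC3(OCCO3)C[C@@H]2C)C(=O)[C@@H]1O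
F15 | step 18 | 2,2-ethylenedioxy-8α-[(2R)-2-methylbutanoyloxy]-10βH-eremophil-11-en-9α-yl 2-(diethoxyphosphoryl)propanoate | C=C(C)[C@H]1C[C@@]2(C)[C@H](CC3(OCCO3)C[C@@H]2C)[C@H](OC(=O)C(C)P(=O)(OCC)OCC)[C@@H]1OC(=O)[C@H](C)CC
A1 | alternative 1 | ring A dienyl ether, tert-butyldimethylsilyl ether of 4,5-dimethyl-3-[(E)-2-(4-methoxybenzyloxy)ethenyl]cyclohex-3-en-1-ol | CC1=C(C[C@@H](O[Si](C)(C)C(C)(C)C)C[C@@H]1C)/C=C/OCc1ccc(OC)cc1
A2 | alternative 1 | methyl acrylate | C=CC(=O)OC
A3 | alternative 1 | endo Diels–Alder adduct (C7 methyl ester cis to the C8 PMB ether, C9=C10 alkene) | COC(=O)[C@@H]1C[C@@]2(C)C(C[C@@H](O[Si](C)(C)C(C)(C)C)C[C@@H]2C)=C[C@@H]1OCc1ccc(OC)cc1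
A4 | alternative 2 | acyclic triene with (E,Z)-diene, (E)-vinyl sulfone, dimethyl ketal and triethylsilyl ether | CC(C)(O[Si](CC)(CC)CC)/C=C/C=C\CC(OC)(OC)C[C@H](C)/C(C)=C/S(=O)(=O)c1ccccc1
A5 | alternative 2 | cis-fused octalin sulfone with C8=C9 alkene | CC(C)(O[Si](CC)(CC)CC)[C@H]1[C@@H](S(=O)(=O)c3ccccc3)[C@@]2(C)[C@H](CC(OC)(OC)C[C@@H]2C)C=C1
A6 | alternative 3 | ring A alkene, tert-butyldimethylsilyl ether of 4,5-dimethylcyclohex-3-en-1-ol | CC1=CC[C@@H](O[Si](C)(C)C(C)(C)C)C[C@@H]1C
A7 | alternative 3 | dichloroketene | O=C=C(Cl)Cl
A8 | alternative 3 | cis-fused dichlorocyclobutanone (C9 carbonyl, C6 dichloromethylene) | ClC1(Cl)C(=O)[C@H]2C[C@@H](O[Si](C)(C)C(C)(C)C)C[C@H](C)[C@@]12C
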